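**Conventions.** Ring A is the hexasubstituted ring: C1 carries the aroyl carbon, C2 OH, C3 the C10 chain, C4 OMe, C5 the (E)-3-methylbut-1-enyl group, C6 OH. Ring B is the 3-hydroxyphenyl ring. The chain is C1' (ArCH2), C2' (stereocentre), C3', C4', C5'(CH3)=C6'H2, with the isopropenyl group on C2'. C2' is R (isopropenyl > CH2Ar > CH2CH2 > H).

**Assumption.** Ketene 9 is not a catalogue compound; it is treated as a stock gas made on demand by cracking acetone. Commercial 1 is the (4R) epoxide as a cis/trans mixture, and both isomers converge in step 1.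

## Analysis of the target

The target is a benzophenone whose ring A is a fully substituted phloroglucinol, joined through the ketone at C1 to ring B. Around ring A the oxygen-bearing carbons C2 (OH), C4 (OMe) and C6 (OH) alternate with the carbon-bearing carbons C1 (aroyl), C3 (chain) and C5 (alkenyl). The three oxygens are differentiated: only the one para to the ketone is methylated. The single stereocentre, C2' (R), sits β to ring A on a chain whose C1' is a non-allylic, β-branched methylene, so the C-alkylation chemistry that serves prenyl halides does not apply. The sensitive groups are the two 1,1-disubstituted alkenes, which cyclise onto the neighbouring C2 phenol under acid, and the electron-rich styrene-type alkene ortho to the C6 phenol. This rules out strong acids, electrophilic halogen and hydrogenation late in the route. The difficulty is the crowding and the bookkeeping of ring A: six different neighbours and no position that an electrophilic substitution would find unaided. Two features invite a de novo construction of ring A. First, the strict O/C alternation C2(O)–C3–C4(O)–C5–C6(O)–C1 is the pattern that a vinylketene and an ynol ether write in a benzannulation. Second, the fragment C3(ring A)–C1'–C2'(isopropenyl)–C3'–C4'–C5'(CH3) is atom for atom the chain C2–C3–C4–C5–C6–C1(CH3) of (R)-limonene, so the terpene's C2 can become ring carbon C3 and its C4 the stereocentre C2'.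

## Retrosynthetic reasoning

**28 back to 22.** The two silyl ethers of 27 are removed last, under non-acidic conditions that leave the alkenes alone. The ketone of 27 comes from carbinol 26 by a neutral oxidation. Carbinol 26 is cut at the bond between the carbinol carbon and ring B, giving aldehyde 23 and aryl Grignard reagent 25 (from bromide 24). The formyl carbon of 23 is attached to C1 of phenol 22 by a magnesium-phenoxide-directed ortho-formylation. C1 is the only free position of 22 and lies ortho to its one free OH, so no regiochemical question arises, and a Friedel–Crafts aroylation under Lewis acid is avoided.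

**22 back to 10 and 17 (key disconnection).** Ring A is cut at C3–C4 and C5–C6. C4 and C5, with the OMe group and the complete alkenyl group, are the two alkyne carbons of ynol ether 17. C6, C1, C2 and C3 are the four ring carbons of cyclobutenone 10. In the forward direction the alkyne is inserted between the carbonyl carbon and the α-carbon of 10, and the four-membered ring becomes the aromatic ring. This single operation places five of the six substituents of ring A. It fixes the O/C alternation through the polarity of the ynol ether. It also delivers the three oxygens already differentiated: C4 as OMe, C2 as a silyl ether, C6 as the only free OH. The precursors are a monocyclic enone and an acyclic enyne, with no aromatic ring at all. The cut is made here because no other pair of ring bonds lets both the terpene-derived chain and the methyl ether arrive in place without later protecting-group exchange.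

**17 back to 13 and 14.** The sp–sp2 bond between the alkyne and the alkene is cut. Methoxyacetylide 15, made in the flask from chloroacetal 14, is transmetalated to zinc reagent 16 and coupled with (E)-vinyl iodide 13, which fixes the alkene geometry before the ring exists. Iodide 13 comes from alkyne 11 by syn-hydrometalation and iodinolysis. A methyl ynol ether is required, not only because the target carries OMe at C4 but because it cannot lose an alkene by retro-ene reaction at the temperature of the key step.

**10 back to 8 and 9.** The cyclobutenone is cut into siloxyalkyne 8 and ketene 9 by a [2+2] cycloaddition. The ketene supplies C6 and C1 of ring A. The silyl group of 8 becomes the protecting group of the C2 oxygen without a separate step.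

**8 back to 1.** The oxygen of 8 is introduced at the terminal carbon of enyne 5 by oxidation of acetylide 6 to ynolate 7 and O-silylation. Enyne 5 comes from keto alkyne 4 by methylenation of the ketone, which creates C5'=C6'. Keto alkyne 4 comes from keto aldehyde 3 by a one-carbon diazophosphonate homologation: the aldehyde carbon becomes the internal alkyne carbon and finally C3 of ring A, and the added carbon becomes C2. Keto aldehyde 3 is the product of oxidative cleavage of the six-membered ring of 1 through diol 2. No bond to the stereocentre is made or broken at any point, so C2' of 28 is C4 of 1 throughout.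

## Alternatives that were turned down

**Alternative 1:** the textbook route cuts C1'–C2'. A fully substituted benzyl bromide A1, built by successive electrophilic substitutions on a symmetrical trioxygenated benzene, would alkylate the enolate of acyl oxazolidinone A2 (Evans alkylation) to give A3. The imide would then be converted into methyl ketone A4 and methylenated to the isopropenyl group. It was turned down for four reasons:
- A1 must itself carry all the ring substituents, installed one at a time among three equivalent positions with three oxygens kept distinct.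
- A1 is an ortho,ortho',para-trioxygenated benzyl bromide that ionises readily to a quinone methide.
- A4 has its stereocentre α to the ketone, where methylenation can epimerise it.
- The stereocentre costs an auxiliary and about five steps after it is set, and the overall count is roughly double that of the chosen route.

**Alternative 2:** a ring-from-ring route in which the fully substituted 4-methoxy-2-pyranone A5 is opened by methoxide at the lactone carbonyl and reclosed by Claisen condensation of the aroylmethyl carbon onto the ester. This would give ring A with the correct 4-OMe/2,6-(OH)2 pattern and the aroyl group in one step. It was turned down because A5 is no simpler than ring A. Its C3 chain would have to come from reductive alkylation with aldehyde A6, whose stereocentre is α to the formyl group and allylic, so it would racemise and conjugate under the amine catalysis. The C5 alkenyl group needs a separate halogenation and coupling, and the aroylmethyl arm a dianion acylation. The reclosure itself can also take the aldol course to a resorcylate.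

**Alternative 3:** an aryne route in which aryne A8, generated from silyl triflate A7 by fluoride, inserts into the C–O bond of a protected 3-hydroxybenzoic acid. This would form C2–O and C1–C(=O) together. The regiochemistry is sound: the C6 alkoxy group beside the triple bond directs the carboxylate oxygen to the distal carbon C2 and leaves the aryl anion at C1 to take the acyl group. It was turned down because A7 already carries the other four substituents plus two adjacent leaving groups on a hexasubstituted ring. The precursor is therefore harder to make than the product, and the key step would contribute only the last two bonds.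

Key step: step 8

## Route

Fragment 1 (steps 1–5) gives cyclobutenone 10, fragment 2 (steps 6–7) gives ynol ether 17, step 8 joins them, and steps 9–12 add ring B.

Step 1
Reactants: 1 (4R)-limonene 1,2-oxide (cis/trans mixture)
Product: 3 (3R)-6-oxo-3-(prop-1-en-2-yl)heptanal, via trans-diol 2 (not isolated)
Conditions: H5IO6, THF/H2O, 0 °C → rt
Reagents that add atoms: water, O
Why: Acid-catalysed hydrolysis of either epoxide isomer gives diol 2, which periodic acid cleaves (Malaprade glycol cleavage); the isopropenyl group is inert and the stereocentre is not touched, so both isomers of 1 should converge on one keto aldehyde.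

Step 2
Reactants: 3 (3R)-6-oxo-3-(prop-1-en-2-yl)heptanal
Product: 4 (5R)-5-(prop-1-en-2-yl)oct-7-yn-2-one
Conditions: dimethyl (1-diazo-2-oxopropyl)phosphonate, K2CO3, MeOH, 0 °C → rt (reagent and base premixed before 3 is added)
Reagents that add atoms: dimethyl (1-diazo-2-oxopropyl)phosphonate, CC(=O)C(=[N+]=[N-])P(=O)(OC)OC
Why: Seyferth–Gilbert homologation with the Ohira–Bestmann reagent is selective for the aldehyde over the methyl ketone; the stereocentre is β to the aldehyde and cannot epimerise.

Step 3
Reactants: 4 (5R)-5-(prop-1-en-2-yl)oct-7-yn-2-one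
Product: 5 (5R)-2-methyl-5-(prop-1-en-2-yl)oct-1-en-7-yne
Conditions: Ph3PCH3Br, KOt-Bu, THF, 0 °C → rt
Reagents that add atoms: methyltriphenylphosphonium bromide, C[P+](c1ccccc1)(c1ccccc1)c1ccccc1.[Br-]
Why: Wittig methylenation of the ketone; the ylide is too weak a base to deprotonate the terminal alkyne, and the stereocentre is remote from the carbonyl group.

Step 4
Reactants: 5 (5R)-2-methyl-5-(prop-1-en-2-yl)oct-1-en-7-yne
Product: 8 {[(4R)-7-methyl-4-(prop-1-en-2-yl)oct-7-en-1-yn-1-yl]oxy}tri(propan-2-yl)silane, via lithium acetylide 6 (not isolated), via lithium ynolate 7 (not isolated)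
Conditions: n-BuLi, THF, −78 °C; LiOOt-Bu (from t-BuOOH and LiN(SiMe3)2), −78 → 0 °C; TIPSOTf, −78 °C → rt
Reagents that add atoms: tert-butyl hydroperoxide, CC(C)(C)OO; triisopropylsilyl trifluoromethanesulfonate, CC(C)[Si](OS(=O)(=O)C(F)(F)F)(C(C)C)C(C)C
Why: The lithium acetylide is oxidised at carbon by the lithium peroxide to the ynolate (a known route to siloxyalkynes), and the bulky silyl triflate traps the ynolate on oxygen; the nucleophilic peroxide does not epoxidise the unactivated alkenes.

Step 5
Reactants: 8 {[(4R)-7-methyl-4-(prop-1-en-2-yl)oct-7-en-1-yn-1-yl]oxy}tri(propan-2-yl)silane; 9 ketene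
Product: 10 2-[(2R)-5-methyl-2-(prop-1-en-2-yl)hex-5-en-1-yl]-3-{[tri(propan-2-yl)silyl]oxy}cyclobut-2-en-1-one
Conditions: 9 (excess, gas stream), CH2Cl2, 0 °C → rt
Reagents that add atoms: none
Why: [2+2] cycloaddition of a ketene with an electron-rich siloxyalkyne, a known entry to 3-siloxycyclobutenones; the ketene carbonyl carbon bonds to the nucleophilic alkyne carbon that carries the chain, and ketene itself does not add to the unactivated alkenes.

Step 6
Reactants: 11 3-methylbut-1-yne
Product: 13 (1E)-1-iodo-3-methylbut-1-ene, via alkenylzirconocene 12 (not isolated)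
Conditions: (C5H5)2Zr(H)Cl, CH2Cl2, rt; I2, 0 °C
Reagents that add atoms: iodine, II
Why: Hydrozirconation is a syn, terminal-selective addition and iodinolysis proceeds with retention, so the E geometry of the future C5 alkenyl group is set here.

Step 7
Reactants: 14 2-chloro-1,1-dimethoxyethane; 13 (1E)-1-iodo-3-methylbut-1-ene
Product: 17 (3E)-1-methoxy-5-methylhex-3-en-1-yne, via lithium methoxyacetylide 15 (not isolated), via chloro(methoxyethynyl)zinc 16 (not isolated)
Conditions: LiNEt2 (3 equiv, from Et2NH and n-BuLi), THF, 0 °C; ZnCl2, 0 °C; 13, Pd(PPh3)4 (5 mol %), rt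
Reagents that add atoms: none
Why: Double elimination and deprotonation of the chloroacetal give the alkoxyacetylide (a known in-flask preparation), and Negishi coupling of the alkynylzinc with the alkenyl iodide under zerovalent palladium proceeds with retention of the E geometry.

Step 8
Reactants: 10 2-[(2R)-5-methyl-2-(prop-1-en-2-yl)hex-5-en-1-yl]-3-{[tri(propan-2-yl)silyl]oxy}cyclobut-2-en-1-one; 17 (3E)-1-methoxy-5-methylhex-3-en-1-yne
Product: 22 3-methoxy-2-[(1E)-3-methylbut-1-en-1-yl]-4-[(2R)-5-methyl-2-(prop-1-en-2-yl)hex-5-en-1-yl]-5-{[tri(propan-2-yl)silyl]oxy}phenol, via vinylketene 18 (not isolated), via vinylcyclobutenone 19 (not isolated), via dienylketene 20 (not isolated), via cyclohexadienone 21 (not isolated)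
Conditions: 17 (2 equiv), toluene (0.5 M), 80 → 110 °C, sealed tube, argon
Reagents that add atoms: none
Why: Danheiser benzannulation (cyclobutenone plus heteroatom-substituted alkyne), run as a four-stage pericyclic cascade; thermal conrotatory 4π opening of 10 gives vinylketene 18. The ketene C=C of 18 then undergoes [2+2] cycloaddition with 17 to give 19: the electrophilic ketene carbonyl carbon bonds to the nucleophilic alkyne carbon remote from OMe (the one carrying the alkenyl group), forming C5–C6, and the ketene α-carbon bonds to the OMe-bearing carbon, forming C3–C4, and this polarity match is what places OMe between the two carbon substituents. Conrotatory 4π opening of 19 gives dienylketene 20, and thermal disrotatory 6π electrocyclisation through the unsubstituted CH2 terminus closes ring A at C1–C6; isomers of 20 with the wrong alkene geometry revert to 19, so the cascade should funnel to 21, which tautomerises to 22. No stereocentre is formed, and C2' lies outside the reacting π system with no acidic hydrogen under neutral thermal conditions, so it is carried through unchanged. The step needs chemoselectivity of 18 for the alkyne of 17 over the unactivated C=C bonds, which the much higher nucleophilicity and the excess of the ynol ether should secure. It also needs a single mode of 6π closure, which is secured because the alkenyl group of 17 ends up on the ketene α-carbon of 20, where it is cross-conjugated and cannot enter a competing hexatriene closure. The methyl ynol ether has no β-hydrogen on its O-alkyl group, so the retro-ene loss of alkene that limits higher alkyl ynol ethers at this temperature is not available.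

Step 9
Reactants: 22 3-methoxy-2-[(1E)-3-methylbut-1-en-1-yl]-4-[(2R)-5-methyl-2-(prop-1-en-2-yl)hex-5-en-1-yl]-5-{[tri(propan-2-yl)silyl]oxy}phenol
Product: 23 2-hydroxy-4-methoxy-3-[(1E)-3-methylbut-1-en-1-yl]-5-[(2R)-5-methyl-2-(prop-1-en-2-yl)hex-5-en-1-yl]-6-{[tri(propan-2-yl)silyl]oxy}benzaldehyde
Conditions: MgCl2, Et3N, (CH2O)n, THF, 65 °C
Reagents that add atoms: paraformaldehyde (as formaldehyde), C=O
Why: Casnati–Skattebøl ortho-formylation: the magnesium phenoxide delivers formaldehyde to the ortho carbon and a second formaldehyde oxidises the hydroxymethyl group; C1 is the only free ring position and is ortho to the free OH, and the non-acidic medium should spare the alkenes and the aryl silyl ether.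

Step 10
Reactants: 23 2-hydroxy-4-methoxy-3-[(1E)-3-methylbut-1-en-1-yl]-5-[(2R)-5-methyl-2-(prop-1-en-2-yl)hex-5-en-1-yl]-6-{[tri(propan-2-yl)silyl]oxy}benzaldehyde; 24 (3-bromophenoxy)(tert-butyl)dimethylsilane
Product: 26 (3-{[tert-butyl(dimethyl)silyl]oxy}phenyl){2-hydroxy-4-methoxy-3-[(1E)-3-methylbut-1-en-1-yl]-5-[(2R)-5-methyl-2-(prop-1-en-2-yl)hex-5-en-1-yl]-6-{[tri(propan-2-yl)silyl]oxy}phenyl}methanol (both carbinol epimers), via arylmagnesium bromide 25 (not isolated)
Conditions: 24, Mg, THF, 40 °C; then 23 (25 in 2.5 equiv), THF, 0 °C → rt; aq NH4Cl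
Reagents that add atoms: none
Why: Grignard addition to the aldehyde; the first equivalent of 25 deprotonates the phenol and the second adds to the carbonyl group, and the new carbinol centre needs no control because it is oxidised in step 11.

Step 11
Reactants: 26 (3-{[tert-butyl(dimethyl)silyl]oxy}phenyl){2-hydroxy-4-methoxy-3-[(1E)-3-methylbut-1-en-1-yl]-5-[(2R)-5-methyl-2-(prop-1-en-2-yl)hex-5-en-1-yl]-6-{[tri(propan-2-yl)silyl]oxy}phenyl}methanol
Product: 27 (3-{[tert-butyl(dimethyl)silyl]oxy}phenyl){2-hydroxy-4-methoxy-3-[(1E)-3-methylbut-1-en-1-yl]-5-[(2R)-5-methyl-2-(prop-1-en-2-yl)hex-5-en-1-yl]-6-{[tri(propan-2-yl)silyl]oxy}phenyl}methanone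
Conditions: MnO2 (activated, excess), CH2Cl2, rt
Reagents that add atoms: none
Why: MnO2 oxidation of a doubly benzylic alcohol under neutral conditions; it removes the carbinol stereocentre and should leave the alkenes and silyl ethers alone, and the crude carbinol is used directly to limit quinone methide formation.

Step 12
Reactants: 27 (3-{[tert-butyl(dimethyl)silyl]oxy}phenyl){2-hydroxy-4-methoxy-3-[(1E)-3-methylbut-1-en-1-yl]-5-[(2R)-5-methyl-2-(prop-1-en-2-yl)hex-5-en-1-yl]-6-{[tri(propan-2-yl)silyl]oxy}phenyl}methanone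
Product: 28 {2,6-dihydroxy-4-methoxy-3-[(1E)-3-methylbut-1-en-1-yl]-5-[(2R)-5-methyl-2-(prop-1-en-2-yl)hex-5-en-1-yl]phenyl}(3-hydroxyphenyl)methanone
Conditions: Bu4NF (2.5 equiv), THF, 0 °C; aq NH4Cl
Reagents that add atoms: none
Why: Fluoride cleavage of both aryl silyl ethers; no acid is used, so the isopropenyl groups should not cyclise onto the freed C2 phenol, and C2' is untouched.

## Compound list

1 | (4R)-limonene 1,2-oxide, cis/trans mixture [(4R)-1-methyl-4-(prop-1-en-2-yl)-7-oxabicyclo[4.1.0]heptane] | CC12CC[C@H](CC1O2)C(=C)C | starting material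
2 | (4R)-1-methyl-4-(prop-1-en-2-yl)cyclohexane-1,2-diol (trans-diol, not isolated) | CC1(O)CC[C@H](CC1O)C(=C)C | intermediate
3 | (3R)-6-oxo-3-(prop-1-en-2-yl)heptanal | CC(=O)CC[C@H](CC=O)C(=C)C | intermediate
4 | (5R)-5-(prop-1-en-2-yl)oct-7-yn-2-one | CC(=O)CC[C@H](CC#C)C(=C)C | intermediate
5 | (5R)-2-methyl-5-(prop-1-en-2-yl)oct-1-en-7-yne | C=C(C)CC[C@H](CC#C)C(=C)C | intermediate
6 | lithium acetylide of 5 (not isolated) | C=C(C)CC[C@H](CC#C[Li])C(=C)C | intermediate
7 | lithium (4R)-7-methyl-4-(prop-1-en-2-yl)oct-7-en-1-yn-1-olate (ynolate, not isolated) | C=C(C)CC[C@H](CC#CO[Li])C(=C)C | intermediate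
8 | {[(4R)-7-methyl-4-(prop-1-en-2-yl)oct-7-en-1-yn-1-yl]oxy}tri(propan-2-yl)silane | C=C(C)CC[C@H](CC#CO[Si](C(C)C)(C(C)C)C(C)C)C(=C)C | intermediate
9 | ketene (ethenone), generated on demand | C=C=O | starting material
10 | 2-[(2R)-5-methyl-2-(prop-1-en-2-yl)hex-5-en-1-yl]-3-{[tri(propan-2-yl)silyl]oxy}cyclobut-2-en-1-one | C=C(C)CC[C@H](CC1=C(O[Si](C(C)C)(C(C)C)C(C)C)CC1=O)C(=C)C | intermediate
11 | 3-methylbut-1-yne | CC(C)C#C | starting material
12 | chloridobis(cyclopentadienyl)[(1E)-3-methylbut-1-en-1-yl]zirconium (not isolated) | CC(C)/C=C/[Zr](Cl)(C1C=CC=C1)C1C=CC=C1 | intermediate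
13 | (1E)-1-iodo-3-methylbut-1-ene | CC(C)/C=C/I | intermediate
14 | 2-chloro-1,1-dimethoxyethane | COC(CCl)OC | starting material
15 | lithium methoxyacetylide (not isolated) | COC#C[Li] | intermediate
16 | chloro(methoxyethynyl)zinc (not isolated) | COC#C[Zn]Cl | intermediate
17 | (3E)-1-methoxy-5-methylhex-3-en-1-yne | COC#C/C=C/C(C)C | intermediate
18 | 2-[(2R)-5-methyl-2-(prop-1-en-2-yl)hex-5-en-1-yl]-3-{[tri(propan-2-yl)silyl]oxy}buta-1,3-dien-1-one (vinylketene, not isolated) | C=C(C)CC[C@H](CC(=C=O)C(=C)O[Si](C(C)C)(C(C)C)C(C)C)C(=C)C | intermediate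
19 | 3-methoxy-2-[(1E)-3-methylbut-1-en-1-yl]-4-[(2R)-5-methyl-2-(prop-1-en-2-yl)hex-5-en-1-yl]-4-(1-{[tri(propan-2-yl)silyl]oxy}ethenyl)cyclobut-2-en-1-one (both epimers at C4, not isolated) | C=C(C)CC[C@H](CC1(C(=C)O[Si](C(C)C)(C(C)C)C(C)C)C(OC)=C(/C=C/C(C)C)C1=O)C(=C)C | intermediate
20 | (3E)-3-methoxy-2-[(1E)-3-methylbut-1-en-1-yl]-4-[(2R)-5-methyl-2-(prop-1-en-2-yl)hex-5-en-1-yl]-5-{[tri(propan-2-yl)silyl]oxy}hexa-1,3,5-trien-1-one (dienylketene, not isolated) | C=C(C)CC[C@H](C/C(C(=C)O[Si](C(C)C)(C(C)C)C(C)C)=C(\OC)C(=C=O)/C=C/C(C)C)C(=C)C | intermediate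
21 | 3-methoxy-2-[(1E)-3-methylbut-1-en-1-yl]-4-[(2R)-5-methyl-2-(prop-1-en-2-yl)hex-5-en-1-yl]-5-{[tri(propan-2-yl)silyl]oxy}cyclohexa-2,4-dien-1-one (not isolated) | C=C(C)CC[C@H](CC1=C(O[Si](C(C)C)(C(C)C)C(C)C)CC(=O)C(/C=C/C(C)C)=C1OC)C(=C)C | intermediate
22 | 3-methoxy-2-[(1E)-3-methylbut-1-en-1-yl]-4-[(2R)-5-methyl-2-(prop-1-en-2-yl)hex-5-en-1-yl]-5-{[tri(propan-2-yl)silyl]oxy}phenol | C=C(C)CC[C@H](Cc1c(O[Si](C(C)C)(C(C)C)C(C)C)cc(O)c(/C=C/C(C)C)c1OC)C(=C)C | intermediate
23 | 2-hydroxy-4-methoxy-3-[(1E)-3-methylbut-1-en-1-yl]-5-[(2R)-5-methyl-2-(prop-1-en-2-yl)hex-5-en-1-yl]-6-{[tri(propan-2-yl)silyl]oxy}benzaldehyde | C=C(C)CC[C@H](Cc1c(O[Si](C(C)C)(C(C)C)C(C)C)c(C=O)c(O)c(/C=C/C(C)C)c1OC)C(=C)C | intermediate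
24 | (3-bromophenoxy)(tert-butyl)dimethylsilane | CC(C)(C)[Si](C)(C)Oc1cccc(Br)c1 | starting material
25 | (3-{[tert-butyl(dimethyl)silyl]oxy}phenyl)magnesium bromide (not isolated) | CC(C)(C)[Si](C)(C)Oc1cccc([Mg]Br)c1 | intermediate
26 | (3-{[tert-butyl(dimethyl)silyl]oxy}phenyl){2-hydroxy-4-methoxy-3-[(1E)-3-methylbut-1-en-1-yl]-5-[(2R)-5-methyl-2-(prop-1-en-2-yl)hex-5-en-1-yl]-6-{[tri(propan-2-yl)silyl]oxy}phenyl}methanol (carbinol epimers) | C=C(C)CC[C@H](Cc1c(O[Si](C(C)C)(C(C)C)C(C)C)c(C(O)c2cccc(O[Si](C)(C)C(C)(C)C)c2)c(O)c(/C=C/C(C)C)c1OC)C(=C)C | intermediate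
27 | (3-{[tert-butyl(dimethyl)silyl]oxy}phenyl){2-hydroxy-4-methoxy-3-[(1E)-3-methylbut-1-en-1-yl]-5-[(2R)-5-methyl-2-(prop-1-en-2-yl)hex-5-en-1-yl]-6-{[tri(propan-2-yl)silyl]oxy}phenyl}methanone | C=C(C)CC[C@H](Cc1c(O[Si](C(C)C)(C(C)C)C(C)C)c(C(=O)c2cccc(O[Si](C)(C)C(C)(C)C)c2)c(O)c(/C=C/C(C)C)c1OC)C(=C)C | intermediate
28 | {2,6-dihydroxy-4-methoxy-3-[(1E)-3-methylbut-1-en-1-yl]-5-[(2R)-5-methyl-2-(prop-1-en-2-yl)hex-5-en-1-yl]phenyl}(3-hydroxyphenyl)methanone (CNP0208548.1) | C=C(C)CC[C@H](Cc1c(O)c(C(=O)c2cccc(O)c2)c(O)c(/C=C/C(C)C)c1OC)C(=C)C | target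

## Step count and risk

Total step count: 12. Longest linear sequence: 10 steps (steps 1, 2, 3, 4, 5, 8, 9, 10, 11, 12). Steps 6 and 7 form the second branch.

**Step 8 (key step).** Most likely to go wrong: vinylketene 18 may be consumed by paths other than the [2+2] addition to 17. These are dimerisation, intramolecular capture by the isopropenyl group (which sits two atoms from the ketene α-carbon), and O-acylation of phenol 22 as it forms. In addition, the conjugated ynol ether 17 may oligomerise at the temperature needed to open the donor-substituted cyclobutenone. Fallback: setting out from 10, the benzannulation would be run with the parent ynol ether, methoxyethyne F1 (from 15 by protonation and distillation into toluene). This should give 3-methoxy-4-[(2R)-5-methyl-2-(prop-1-en-2-yl)hex-5-en-1-yl]-5-{[tri(propan-2-yl)silyl]oxy}phenol F2, which has C5 and C1 free. Magnesium-mediated ortho-formylation with one equivalent of formaldehyde should prefer C5, which is flanked by OH and OMe, over C1, which is shielded by the triisopropylsilyl ether. The product would be 6-hydroxy-2-methoxy-3-[(2R)-5-methyl-2-(prop-1-en-2-yl)hex-5-en-1-yl]-4-{[tri(propan-2-yl)silyl]oxy}benzaldehyde F3. Julia–Kocienski olefination of F3 with 5-[(2-methylpropyl)sulfonyl]-1-phenyl-1H-tetrazole F4 (KN(SiMe3)2, THF, −78 °C → rt) should install the (E)-alkene and come back to the route at 22.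

**Step 7.** Most likely to go wrong: incomplete formation or decay of acetylide 15 before transmetalation, and hydration, oligomerisation or evaporative loss of the small ynol ether 17 during isolation. Fallback: setting out from 15, 1,2-addition to 3-methylbutanal would give 1-methoxy-5-methylhex-1-yn-3-ol F5. Its conversion into 1-methoxy-5-methylhex-1-yn-3-yl methanesulfonate F6 (MsCl, Et3N, −20 °C) and elimination with DBU should form the conjugated (E)-enyne by carbonyl addition and dehydration instead of cross-coupling. This comes back at 17.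

**Step 5.** Most likely to go wrong: poor control of the ketene gas stream (under- or over-delivery) and desilylative hydrolysis of the vinylogous silyl ester 10 during work-up and chromatography. Fallback: setting out from 8, dichloroketene generated in the flask (Cl3CCOCl, Zn–Cu couple, Et2O, one equivalent to spare the alkenes) would give 4,4-dichloro-2-[(2R)-5-methyl-2-(prop-1-en-2-yl)hex-5-en-1-yl]-3-{[tri(propan-2-yl)silyl]oxy}cyclobut-2-en-1-one F7. Reductive dechlorination (Zn, TMEDA, AcOH, EtOH) comes back at 10.

**Step 2.** Most likely to go wrong: intramolecular aldol condensation of the 1,6-keto aldehyde to a cyclopentene under K2CO3/MeOH before the homologation is complete. Fallback: setting out from 3, neutral Corey–Fuchs dibromo-olefination (CBr4, PPh3, CH2Cl2, 0 °C) would give (5R)-8,8-dibromo-5-(prop-1-en-2-yl)oct-7-en-2-one F8. Wittig methylenation then gives (4R)-1,1-dibromo-7-methyl-4-(prop-1-en-2-yl)octa-1,7-diene F9. Treatment with n-BuLi (2 equiv, THF, −78 °C) gives the acetylide directly, which comes back at 6 inside step 4.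

**Step 9.** Most likely to go wrong: slow formylation at C1 because of shielding by the neighbouring triisopropylsilyl ether, with quinone methide side reactions of the hydroxymethyl intermediate on prolonged heating. Fallback: setting out from 22, the silyl ether would be removed first (Bu4NF) to give 5-methoxy-4-[(1E)-3-methylbut-1-en-1-yl]-6-[(2R)-5-methyl-2-(prop-1-en-2-yl)hex-5-en-1-yl]benzene-1,3-diol F10, in which C1 is flanked by two free OH groups. The same formylation should then give 2,6-dihydroxy-4-methoxy-3-[(1E)-3-methylbut-1-en-1-yl]-5-[(2R)-5-methyl-2-(prop-1-en-2-yl)hex-5-en-1-yl]benzaldehyde F11. Addition of 25 (excess) gives (3-{[tert-butyl(dimethyl)silyl]oxy}phenyl){2,6-dihydroxy-4-methoxy-3-[(1E)-3-methylbut-1-en-1-yl]-5-[(2R)-5-methyl-2-(prop-1-en-2-yl)hex-5-en-1-yl]phenyl}methanol F12. MnO2 oxidation gives (3-{[tert-butyl(dimethyl)silyl]oxy}phenyl){2,6-dihydroxy-4-methoxy-3-[(1E)-3-methylbut-1-en-1-yl]-5-[(2R)-5-methyl-2-(prop-1-en-2-yl)hex-5-en-1-yl]phenyl}methanone F13. Final desilylation comes back at 28.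

## Further compounds

F1 | step 8 | methoxyethyne | COC#C
F2 | step 8 | 3-methoxy-4-[(2R)-5-methyl-2-(prop-1-en-2-yl)hex-5-en-1-yl]-5-{[tri(propan-2-yl)silyl]oxy}phenol | C=C(C)CC[C@H](Cc1c(O[Si](C(C)C)(C(C)C)C(C)C)cc(O)cc1OC)C(=C)C
F3 | step 8 | 6-hydroxy-2-methoxy-3-[(2R)-5-methyl-2-(prop-1-en-2-yl)hex-5-en-1-yl]-4-{[tri(propan-2-yl)silyl]oxy}benzaldehyde | C=C(C)CC[C@H](Cc1c(O[Si](C(C)C)(C(C)C)C(C)C)cc(O)c(C=O)c1OC)C(=C)C
F4 | step 8 | 5-[(2-methylpropyl)sulfonyl]-1-phenyl-1H-tetrazole | CC(C)CS(=O)(=O)c1nnnn1-c1ccccc1
F5 | step 7 | 1-methoxy-5-methylhex-1-yn-3-ol (racemic) | COC#CC(O)CC(C)C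
F6 | step 7 | 1-methoxy-5-methylhex-1-yn-3-yl methanesulfonate (racemic) | COC#CC(OS(C)(=O)=O)CC(C)C
F7 | step 5 | 4,4-dichloro-2-[(2R)-5-methyl-2-(prop-1-en-2-yl)hex-5-en-1-yl]-3-{[tri(propan-2-yl)silyl]oxy}cyclobut-2-en-1-one | C=C(C)CC[C@H](CC1=C(O[Si](C(C)C)(C(C)C)C(C)C)C(Cl)(Cl)C1=O)C(=C)C
F8 | step 2 | (5R)-8,8-dibromo-5-(prop-1-en-2-yl)oct-7-en-2-one | CC(=O)CC[C@H](CC=C(Br)Br)C(=C)C
F9 | step 2 | (4R)-1,1-dibromo-7-methyl-4-(prop-1-en-2-yl)octa-1,7-diene | C=C(C)CC[C@H](CC=C(Br)Br)C(=C)C
F10 | step 9 | 5-methoxy-4-[(1E)-3-methylbut-1-en-1-yl]-6-[(2R)-5-methyl-2-(prop-1-en-2-yl)hex-5-en-1-yl]benzene-1,3-diol | C=C(C)CC[C@H](Cc1c(O)cc(O)c(/C=C/C(C)C)c1OC)C(=C)C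
F11 | step 9 | 2,6-dihydroxy-4-methoxy-3-[(1E)-3-methylbut-1-en-1-yl]-5-[(2R)-5-methyl-2-(prop-1-en-2-yl)hex-5-en-1-yl]benzaldehyde | C=C(C)CC[C@H](Cc1c(O)c(C=O)c(O)c(/C=C/C(C)C)c1OC)C(=C)C
F12 | step 9 | (3-{[tert-butyl(dimethyl)silyl]oxy}phenyl){2,6-dihydroxy-4-methoxy-3-[(1E)-3-methylbut-1-en-1-yl]-5-[(2R)-5-methyl-2-(prop-1-en-2-yl)hex-5-en-1-yl]phenyl}methanol (carbinol epimers) | C=C(C)CC[C@H](Cc1c(O)c(C(O)c2cccc(O[Si](C)(C)C(C)(C)C)c2)c(O)c(/C=C/C(C)C)c1OC)C(=C)C
F13 | step 9 | (3-{[tert-butyl(dimethyl)silyl]oxy}phenyl){2,6-dihydroxy-4-methoxy-3-[(1E)-3-methylbut-1-en-1-yl]-5-[(2R)-5-methyl-2-(prop-1-en-2-yl)hex-5-en-1-yl]phenyl}methanone | C=C(C)CC[C@H](Cc1c(O)c(C(=O)c2cccc(O[Si](C)(C)C(C)(C)C)c2)c(O)c(/C=C/C(C)C)c1OC)C(=C)C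
A1 | alternative 1 | 2-(bromomethyl)-3-methoxy-1,5-bis(methoxymethoxy)-4-[(1E)-3-methylbut-1-en-1-yl]benzene | BrCc1c(OCOC)cc(OCOC)c(/C=C/C(C)C)c1OC
A2 | alternative 1 | (4S)-4-benzyl-3-(5-methylhex-5-enoyl)-1,3-oxazolidin-2-one | C=C(C)CCCC(=O)N1C(=O)OC[C@@H]1Cc1ccccc1
A3 | alternative 1 | (4S)-4-benzyl-3-[(2R)-2-({2-methoxy-4,6-bis(methoxymethoxy)-3-[(1E)-3-methylbut-1-en-1-yl]phenyl}methyl)-5-methylhex-5-enoyl]-1,3-oxazolidin-2-one | C=C(C)CC[C@H](Cc1c(OCOC)cc(OCOC)c(/C=C/C(C)C)c1OC)C(=O)N1C(=O)OC[C@@H]1Cc1ccccc1
A4 | alternative 1 | (3R)-3-({2-methoxy-4,6-bis(methoxymethoxy)-3-[(1E)-3-methylbut-1-en-1-yl]phenyl}methyl)-6-methylhept-6-en-2-one | C=C(C)CC[C@H](Cc1c(OCOC)cc(OCOC)c(/C=C/C(C)C)c1OC)C(C)=O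
A5 | alternative 2 | 6-[2-(3-{[tert-butyl(dimethyl)silyl]oxy}phenyl)-2-oxoethyl]-4-methoxy-5-[(1E)-3-methylbut-1-en-1-yl]-3-[(2R)-5-methyl-2-(prop-1-en-2-yl)hex-5-en-1-yl]-2H-pyran-2-one | C=C(C)CC[C@H](CC1=C(OC)C(/C=C/C(C)C)=C(CC(=O)c2cccc(O[Si](C)(C)C(C)(C)C)c2)OC1=O)C(=C)C
A6 | alternative 2 | (2S)-5-methyl-2-(prop-1-en-2-yl)hex-5-enal | C=C(C)CC[C@H](C=O)C(=C)C
A7 | alternative 3 | 3-methoxy-5-(methoxymethoxy)-4-[(1E)-3-methylbut-1-en-1-yl]-2-[(2R)-5-methyl-2-(prop-1-en-2-yl)hex-5-en-1-yl]-6-(trimethylsilyl)phenyl trifluoromethanesulfonate | C=C(C)CC[C@H](Cc1c(OS(=O)(=O)C(F)(F)F)c([Si](C)(C)C)c(OCOC)c(/C=C/C(C)C)c1OC)C(=C)C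
A8 | alternative 3 | 4-methoxy-6-(methoxymethoxy)-5-[(1E)-3-methylbut-1-en-1-yl]-3-[(2R)-5-methyl-2-(prop-1-en-2-yl)hex-5-en-1-yl]benzyne (triple bond C1–C2) | C=C(C)CC[C@H](CC1=C(OC)C(/C=C/C(C)C)=C(OCOC)C#C1)C(=C)C
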